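**Retrosynthetic overview**

1. Numbering: ring A is the oxygen-free trimethylcyclohexene (C1 = CMe2, C2–C4 = CH2, C5 = methyl-bearing sp2 carbon, C6 = chain-bearing sp2 carbon); ring B is the acyloxy ring (C1'–C6', oxygen on C3'); the chain is C7–C15 and C15'–C7'.
2. Late disconnections: the ester C–O bond (oleoyl chloride, last step), then C11=C12 and C11'=C12' by two Wittig reactions on the all-E C10 dialdehyde (C15 + C10 + C15), then C6–C7 (Suzuki–Miyaura) and C6'–C7' (Stille) to a common six-carbon dienyl unit.
3. Key disconnection: ring A is closed at C1–C2 by a copper-catalysed borylative cyclisation of an acyclic, achiral tetrasubstituted allene tosylate. One operation should deliver the ring, the tetrasubstituted C5=C6 alkene, the quaternary C1 and a boron handle on C6.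
4. Enabling feature: in ring A the tetrasubstituted C5=C6 double bond sits next to the quaternary gem-dimethyl C1, so C5–C6–C1 is an allyl triad that maps onto an allene C5=C6=C1. Boron adds to the central atom C6 (the atom that carries the polyene), and the 2-boryl allylcopper can close a six-membered ring only through C1 (C5 would give a cyclobutane).
5. Ring order: ring B is taken intact and enantiopure from (4R,6R)-actinol, whose carbinol carbon becomes C3' and is never touched; ring A is the only ring that is formed (step 5).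

Key step: step 5

Assumption: (4R,6R)-4-hydroxy-2,2,6-trimethylcyclohexanone and all-E 2,7-dimethylocta-2,4,6-trienedial, both bulk carotenoid intermediates, are treated as purchasable, and all polyene steps are run under argon with exclusion of light.

**Route**

Step 1
Reactants: 1 tert-butyldimethyl(pent-4-yn-1-yloxy)silane; 2 acetone
Product: 5 7-[(tert-butyldimethylsilyl)oxy]-2-methylhept-3-yn-2-yl acetate, via lithium acetylide 3 (not isolated), via lithium alkoxide 4 (not isolated)
Conditions: n-BuLi, THF, −78 °C; acetone, −78 → 0 °C; Ac2O, 0 °C → rt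
Reagents that add atoms: acetic anhydride, CC(=O)OC(C)=O
Why: Deprotonation of the terminal alkyne, 1,2-addition of the acetylide to acetone and O-acetylation of the tertiary lithium alkoxide in the same flask (acetylide addition followed by acylation) should give the tertiary propargylic acetate directly; no stereocentre is formed.

Step 2
Reactants: 5 7-[(tert-butyldimethylsilyl)oxy]-2-methylhept-3-yn-2-yl acetate
Product: 6 tert-butyl[(4,6-dimethylhepta-4,5-dien-1-yl)oxy]dimethylsilane
Conditions: MeMgBr, CuI (10 mol %), LiBr (20 mol %), THF, −20 → 0 °C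
Reagents that add atoms: methylmagnesium bromide, C[Mg]Br
Why: Copper-catalysed anti-SN2' substitution of a tertiary propargylic acetate by a Grignard reagent is the standard entry to tetrasubstituted allenes, the methyl group entering at the chain-bearing alkyne carbon; the allene is achiral because one terminus carries two methyl groups.

Step 3
Reactants: 6 tert-butyl[(4,6-dimethylhepta-4,5-dien-1-yl)oxy]dimethylsilane
Product: 7 4,6-dimethylhepta-4,5-dien-1-ol
Conditions: TBAF, THF, 0 °C → rt
Reagents that add atoms: none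
Why: Fluoride cleavage of the primary silyl ether (desilylation) should leave the allene untouched.

Step 4
Reactants: 7 4,6-dimethylhepta-4,5-dien-1-ol
Product: 8 4,6-dimethylhepta-4,5-dien-1-yl 4-methylbenzenesulfonate
Conditions: TsCl, Et3N, DMAP (cat.), CH2Cl2, 0 °C
Reagents that add atoms: 4-methylbenzenesulfonyl chloride, Cc1ccc(cc1)S(=O)(=O)Cl
Why: Tosylation of the primary alcohol under amine/DMAP catalysis installs the leaving group at the future C2 without affecting the allene.

Step 5
Reactants: 8 4,6-dimethylhepta-4,5-dien-1-yl 4-methylbenzenesulfonate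
Product: 10 4,4,5,5-tetramethyl-2-(2,6,6-trimethylcyclohex-1-en-1-yl)-1,3,2-dioxaborolane, via allylcopper 9 (not isolated)
Conditions: (IMes)CuCl (10 mol %; IMes = 1,3-bis(2,4,6-trimethylphenyl)imidazol-2-ylidene), B2pin2, KOtBu, THF (dilute), 40 °C
Reagents that add atoms: bis(pinacolato)diboron, CC1(C)OB(OC1(C)C)B1OC(C)(C)C(C)(C)O1
Why: Proposed new method: LCu–Bpin (from (IMes)CuCl, KOtBu and B2pin2) should add across the allene of 8 with boron going to the central carbon C6 and copper to a fully substituted terminus, giving the 2-boryl allylcopper 9, whose sigma forms (Cu on C1 or on C5) and both geometries about the nascent C5=C6 bond interconvert by 1,3-copper shift, and the CMe2 terminus C1 then displaces the tosylate at C2 to form the C1–C2 bond. The closest known reaction types are the copper-catalysed borylcupration of allenes with capture of the 2-boryl allylcopper by carbon electrophiles at its gamma carbon, and the copper-catalysed borylative cyclisation of alkenyl sulfonates and halides, in which an organocopper closes a ring on a tethered sp3 electrophile; new here are the tetrasubstituted allene and ring closure through the distal allyl terminus onto an alkyl tosylate. Ring A closes in a 6-exo-tet mode at C2 with the allyl unit inside the new ring, so that C5=C6 ends up endocyclic and tetrasubstituted with boron on C6. No stereocentre is formed; the quaternary C1 comes from the gem-dimethyl allene terminus. The step needs boron on C6 (secured by both allene termini being fully substituted), alkylation at C1 and not at C5 (six-membered against four-membered ring, with the isomeric allylcopper forms funnelled to the cyclisable one by the 1,3-shift), and borylcupration ahead of direct substitution of the leaving group (secured by choosing a tosylate in place of a halide).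

Step 6
Reactants: 11 (E)-3-methylpent-2-en-4-yn-1-ol
Product: 12 (2E,4E)-3-methyl-5-(tributylstannyl)penta-2,4-dien-1-ol
Conditions: Bu3SnH, PdCl2(PPh3)2 (2 mol %), THF, 0 °C → rt
Reagents that add atoms: tributyltin hydride, CCCC[SnH](CCCC)CCCC
Why: Palladium-catalysed syn-hydrostannation of the terminal alkyne of a conjugated enyne should place tin on the terminal carbon and set the new double bond E by cis addition of H and Sn, the existing 2E bond being retained.

Step 7
Reactants: 12 (2E,4E)-3-methyl-5-(tributylstannyl)penta-2,4-dien-1-ol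
Product: 13 (2E,4E)-5-iodo-3-methylpenta-2,4-dien-1-ol
Conditions: I2, CH2Cl2, 0 °C, dark
Reagents that add atoms: iodine, II
Why: Iododestannylation of an alkenylstannane proceeds with retention of double-bond geometry.

Step 8
Reactants: 10 4,4,5,5-tetramethyl-2-(2,6,6-trimethylcyclohex-1-en-1-yl)-1,3,2-dioxaborolane; 13 (2E,4E)-5-iodo-3-methylpenta-2,4-dien-1-ol
Product: 14 (2E,4E)-3-methyl-5-(2,6,6-trimethylcyclohex-1-en-1-yl)penta-2,4-dien-1-ol
Conditions: Pd(OAc)2 (5 mol %), SPhos (10 mol %), K3PO4, THF/H2O, 45 °C, dark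
Reagents that add atoms: none
Why: Suzuki–Miyaura coupling of the hindered tetrasubstituted cyclohexenyl boronate with the E-alkenyl iodide, helped by an electron-rich biarylphosphine, should form the C6–C7 bond with retention of both alkene geometries.

Step 9
Reactants: 14 (2E,4E)-3-methyl-5-(2,6,6-trimethylcyclohex-1-en-1-yl)penta-2,4-dien-1-ol
Product: 15 [(2E,4E)-3-methyl-5-(2,6,6-trimethylcyclohex-1-en-1-yl)penta-2,4-dien-1-yl]triphenylphosphonium bromide
Conditions: PPh3·HBr, MeOH, rt, dark
Reagents that add atoms: triphenylphosphine hydrobromide, [Br-].c1ccc(cc1)[PH+](c1ccccc1)c1ccccc1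
Why: Acid ionisation of the dienylic alcohol and capture of the pentadienyl cation at its primary terminus by triphenylphosphine (phosphonium salt formation) should give the fully conjugated, thermodynamically preferred salt.

Step 10
Reactants: 16 (4R,6R)-4-hydroxy-2,2,6-trimethylcyclohexan-1-one
Product: 17 (4R,6R)-4-[(tert-butyldimethylsilyl)oxy]-2,2,6-trimethylcyclohexan-1-one
Conditions: TBSCl, imidazole, DMF, rt
Reagents that add atoms: tert-butyldimethylsilyl chloride, CC(C)(C)[Si](C)(C)Cl
Why: Imidazole-promoted silylation protects the secondary alcohol before enolate chemistry and touches neither stereocentre.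

Step 11
Reactants: 17 (4R,6R)-4-[(tert-butyldimethylsilyl)oxy]-2,2,6-trimethylcyclohexan-1-one
Product: 19 (4R)-4-[(tert-butyldimethylsilyl)oxy]-2,6,6-trimethylcyclohex-1-en-1-yl trifluoromethanesulfonate, via lithium enolate 18 (not isolated)
Conditions: LiN(iPr)2 (LDA), THF, −78 °C; PhNTf2, −78 °C → rt
Reagents that add atoms: N-phenylbis(trifluoromethanesulfonimide), O=S(=O)(N(c1ccccc1)S(=O)(=O)C(F)(F)F)C(F)(F)F
Why: The ketone can enolise only towards its methyl-bearing alpha carbon (the other is quaternary), so deprotonation and O-sulfonylation (enol triflate formation) should give one regioisomer; the methyl-bearing stereocentre is erased and the silyloxy-bearing one, remote from the enolate, keeps its R configuration.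

Step 12
Reactants: 19 (4R)-4-[(tert-butyldimethylsilyl)oxy]-2,6,6-trimethylcyclohex-1-en-1-yl trifluoromethanesulfonate; 12 (2E,4E)-3-methyl-5-(tributylstannyl)penta-2,4-dien-1-ol
Product: 20 (2E,4E)-5-[(4R)-4-[(tert-butyldimethylsilyl)oxy]-2,6,6-trimethylcyclohex-1-en-1-yl]-3-methylpenta-2,4-dien-1-ol
Conditions: Pd2(dba)3 (2.5 mol %), AsPh3 (20 mol %), LiCl, NMP, 60 °C
Reagents that add atoms: none
Why: Stille coupling of the hindered enol triflate with the E,E-dienylstannane under soft-ligand conditions should form the C6'–C7' bond with retention of alkene geometry and without affecting C3'.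

Step 13
Reactants: 20 (2E,4E)-5-[(4R)-4-[(tert-butyldimethylsilyl)oxy]-2,6,6-trimethylcyclohex-1-en-1-yl]-3-methylpenta-2,4-dien-1-ol
Product: 21 (2E,4E)-5-[(4R)-4-hydroxy-2,6,6-trimethylcyclohex-1-en-1-yl]-3-methylpenta-2,4-dien-1-ol
Conditions: TBAF, THF, rt
Reagents that add atoms: none
Why: Fluoride desilylation frees the C3' hydroxyl, which the following phosphonium and Wittig steps tolerate unprotected.

Step 14
Reactants: 21 (2E,4E)-5-[(4R)-4-hydroxy-2,6,6-trimethylcyclohex-1-en-1-yl]-3-methylpenta-2,4-dien-1-ol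
Product: 22 {(2E,4E)-5-[(4R)-4-hydroxy-2,6,6-trimethylcyclohex-1-en-1-yl]-3-methylpenta-2,4-dien-1-yl}triphenylphosphonium bromide
Conditions: PPh3·HBr, MeOH, rt, dark
Reagents that add atoms: triphenylphosphine hydrobromide, [Br-].c1ccc(cc1)[PH+](c1ccccc1)c1ccccc1
Why: Only the dienylic primary alcohol ionises under the mild acid, so phosphonium salt formation should occur at the chain terminus while the secondary homoallylic C3' alcohol and its configuration are retained.

Step 15
Reactants: 22 {(2E,4E)-5-[(4R)-4-hydroxy-2,6,6-trimethylcyclohex-1-en-1-yl]-3-methylpenta-2,4-dien-1-yl}triphenylphosphonium bromide; 23 (2E,4E,6E)-2,7-dimethylocta-2,4,6-trienedial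
Product: 25 (3R)-3-hydroxy-12'-apo-β-caroten-12'-al, via phosphorus ylide 24 (not isolated)
Conditions: NaOMe, CH2Cl2/MeOH, 0 °C → rt, dark (23 in excess); then heptane, 90 °C
Reagents that add atoms: none
Why: Wittig olefination of one formyl group of the dialdehyde, used in excess, forms C11'=C12', and heating should convert the sterically hindered Z isomer at the new bond into the E isomer (stereoconvergent thermal isomerisation), giving the all-E C25 aldehyde.

Step 16
Reactants: 15 [(2E,4E)-3-methyl-5-(2,6,6-trimethylcyclohex-1-en-1-yl)penta-2,4-dien-1-yl]triphenylphosphonium bromide; 25 (3R)-3-hydroxy-12'-apo-β-caroten-12'-al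
Product: 27 (3R)-β,β-caroten-3-ol (β-cryptoxanthin), via phosphorus ylide 26 (not isolated)
Conditions: NaOMe, CH2Cl2/MeOH, rt, dark; then EtOH, reflux; crystallisation
Reagents that add atoms: none
Why: The second Wittig olefination forms C11=C12 and completes the C40 chain, and heating should funnel the hindered 11Z isomer to the crystalline all-E polyene; C3' is not affected.

Step 17
Reactants: 27 (3R)-β,β-caroten-3-ol; 28 (9Z)-octadec-9-enoyl chloride
Product: 29 (3R)-β,β-caroten-3-yl (9Z)-octadec-9-enoate (CNP0152321.1)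
Conditions: pyridine, DMAP (cat.), CH2Cl2, 0 °C → rt, dark
Reagents that add atoms: none
Why: O-Acylation of the secondary alcohol by the acid chloride under nucleophilic catalysis (esterification) proceeds with retention at C3' because the C–O bond is not broken, and the buffered, cold conditions should spare the polyene and the Z alkene of the acyl chain.

**Compound list**

1 | tert-butyldimethyl(pent-4-yn-1-yloxy)silane | C#CCCCO[Si](C)(C)C(C)(C)C | starting material
2 | acetone | CC(C)=O | starting material
3 | lithium acetylide of 1, [5-[(tert-butyldimethylsilyl)oxy]pent-1-yn-1-yl]lithium | [Li]C#CCCCO[Si](C)(C)C(C)(C)C | intermediate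
4 | lithium 7-[(tert-butyldimethylsilyl)oxy]-2-methylhept-3-yn-2-olate | [Li]OC(C)(C)C#CCCCO[Si](C)(C)C(C)(C)C | intermediate
5 | 7-[(tert-butyldimethylsilyl)oxy]-2-methylhept-3-yn-2-yl acetate | CC(=O)OC(C)(C)C#CCCCO[Si](C)(C)C(C)(C)C | intermediate
6 | tert-butyl[(4,6-dimethylhepta-4,5-dien-1-yl)oxy]dimethylsilane | CC(C)=C=C(C)CCCO[Si](C)(C)C(C)(C)C | intermediate
7 | 4,6-dimethylhepta-4,5-dien-1-ol | CC(C)=C=C(C)CCCO | intermediate
8 | 4,6-dimethylhepta-4,5-dien-1-yl 4-methylbenzenesulfonate | CC(C)=C=C(C)CCCOS(=O)(=O)c1ccc(C)cc1 | intermediate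
9 | {2,4-dimethyl-3-(4,4,5,5-tetramethyl-1,3,2-dioxaborolan-2-yl)-7-[(4-methylbenzenesulfonyl)oxy]hept-3-en-2-yl}[1,3-bis(2,4,6-trimethylphenyl)imidazol-2-ylidene]copper (sigma form with copper on the CMe2 carbon, in equilibrium with its 1,3-shifted form; alkene geometry not fixed) | Cc1cc(C)c(c(C)c1)N2C=C[N+](=C2[Cu-]C(C)(C)C(B3OC(C)(C)C(C)(C)O3)=C(C)CCCOS(=O)(=O)c4ccc(C)cc4)c5c(C)cc(C)cc5C | intermediate
10 | 4,4,5,5-tetramethyl-2-(2,6,6-trimethylcyclohex-1-en-1-yl)-1,3,2-dioxaborolane | CC1=C(B2OC(C)(C)C(C)(C)O2)C(C)(C)CCC1 | intermediate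
11 | (E)-3-methylpent-2-en-4-yn-1-ol | OC/C=C(C)/C#C | starting material
12 | (2E,4E)-3-methyl-5-(tributylstannyl)penta-2,4-dien-1-ol | OC/C=C(C)/C=C/[Sn](CCCC)(CCCC)CCCC | intermediate
13 | (2E,4E)-5-iodo-3-methylpenta-2,4-dien-1-ol | OC/C=C(C)/C=C/I | intermediate
14 | (2E,4E)-3-methyl-5-(2,6,6-trimethylcyclohex-1-en-1-yl)penta-2,4-dien-1-ol | OC/C=C(C)/C=C/C1=C(C)CCCC1(C)C | intermediate
15 | [(2E,4E)-3-methyl-5-(2,6,6-trimethylcyclohex-1-en-1-yl)penta-2,4-dien-1-yl]triphenylphosphonium bromide | CC1=C(/C=C/C(C)=C/C[P+](c2ccccc2)(c2ccccc2)c2ccccc2)C(C)(C)CCC1.[Br-] | intermediate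
16 | (4R,6R)-4-hydroxy-2,2,6-trimethylcyclohexan-1-one (actinol) | O[C@@H]1C[C@@H](C)C(=O)C(C)(C)C1 | starting material
17 | (4R,6R)-4-[(tert-butyldimethylsilyl)oxy]-2,2,6-trimethylcyclohexan-1-one | CC(C)(C)[Si](C)(C)O[C@@H]1C[C@@H](C)C(=O)C(C)(C)C1 | intermediate
18 | lithium (4R)-4-[(tert-butyldimethylsilyl)oxy]-2,6,6-trimethylcyclohex-1-en-1-olate | CC(C)(C)[Si](C)(C)O[C@@H]1CC(C)=C(O[Li])C(C)(C)C1 | intermediate
19 | (4R)-4-[(tert-butyldimethylsilyl)oxy]-2,6,6-trimethylcyclohex-1-en-1-yl trifluoromethanesulfonate | CC(C)(C)[Si](C)(C)O[C@@H]1CC(C)=C(OS(=O)(=O)C(F)(F)F)C(C)(C)C1 | intermediate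
20 | (2E,4E)-5-[(4R)-4-[(tert-butyldimethylsilyl)oxy]-2,6,6-trimethylcyclohex-1-en-1-yl]-3-methylpenta-2,4-dien-1-ol | CC(C)(C)[Si](C)(C)O[C@@H]1CC(C)=C(/C=C/C(C)=C/CO)C(C)(C)C1 | intermediate
21 | (2E,4E)-5-[(4R)-4-hydroxy-2,6,6-trimethylcyclohex-1-en-1-yl]-3-methylpenta-2,4-dien-1-ol | O[C@@H]1CC(C)=C(/C=C/C(C)=C/CO)C(C)(C)C1 | intermediate
22 | {(2E,4E)-5-[(4R)-4-hydroxy-2,6,6-trimethylcyclohex-1-en-1-yl]-3-methylpenta-2,4-dien-1-yl}triphenylphosphonium bromide | O[C@@H]1CC(C)=C(/C=C/C(C)=C/C[P+](c2ccccc2)(c2ccccc2)c2ccccc2)C(C)(C)C1.[Br-] | intermediate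
23 | (2E,4E,6E)-2,7-dimethylocta-2,4,6-trienedial | O=C/C(C)=C/C=C/C=C(C)/C=O | starting material
24 | {(2E,4E)-5-[(4R)-4-hydroxy-2,6,6-trimethylcyclohex-1-en-1-yl]-3-methylpenta-2,4-dien-1-ylidene}triphenylphosphorane | O[C@@H]1CC(C)=C(/C=C/C(C)=C/C=P(c2ccccc2)(c2ccccc2)c2ccccc2)C(C)(C)C1 | intermediate
25 | (3R)-3-hydroxy-12'-apo-β-caroten-12'-al, (2E,4E,6E,8E,10E,12E)-13-[(4R)-4-hydroxy-2,6,6-trimethylcyclohex-1-en-1-yl]-2,7,11-trimethyltrideca-2,4,6,8,10,12-hexaenal | O[C@@H]1CC(C)=C(/C=C/C(C)=C/C=C/C(C)=C/C=C/C=C(C)/C=O)C(C)(C)C1 | intermediate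
26 | [(2E,4E)-3-methyl-5-(2,6,6-trimethylcyclohex-1-en-1-yl)penta-2,4-dien-1-ylidene]triphenylphosphorane | CC1=C(/C=C/C(C)=C/C=P(c2ccccc2)(c2ccccc2)c2ccccc2)C(C)(C)CCC1 | intermediate
27 | (3R)-β,β-caroten-3-ol (β-cryptoxanthin) | O[C@@H]1CC(C)=C(/C=C/C(C)=C/C=C/C(C)=C/C=C/C=C(C)/C=C/C=C(C)/C=C/C2=C(C)CCCC2(C)C)C(C)(C)C1 | intermediate
28 | (9Z)-octadec-9-enoyl chloride (oleoyl chloride) | CCCCCCCC/C=C\CCCCCCCC(Cl)=O | starting material
29 | (3R)-β,β-caroten-3-yl (9Z)-octadec-9-enoate (CNP0152321.1) | CCCCCCCC/C=C\CCCCCCCC(=O)O[C@@H]1CC(C)=C(/C=C/C(C)=C/C=C/C(C)=C/C=C/C=C(C)/C=C/C=C(C)/C=C/C2=C(C)CCCC2(C)C)C(C)(C)C1 | target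

**Step count and risks**

Total steps: 17. Longest linear sequence: 9 (steps 1, 2, 3, 4, 5, 8, 9, 16, 17).

Steps most likely to fail:

1. Step 5 (the proposed new method). Borylcupration of the hindered tetrasubstituted allene may be slow, so that direct substitution at the tosylate takes over, or the allylcopper may close through C5 to a cyclobutane or be protonated before it cyclises. The fallback uses known chemistry, sets out from tosylate 8 and comes back to the route at dienol 14, so that 10 and 13 are not needed. Hydroboration of the allene with 9-BBN in THF, which places boron on the central allene carbon of a tetrasubstituted allene, would give the alkenylborane 5-(9-borabicyclo[3.3.1]nonan-9-yl)-4,6-dimethylhept-4-en-1-yl 4-methylbenzenesulfonate F1 (not isolated; the position of its double bond is immaterial), and oxidation with NaBO3 in aqueous THF would give 4,6-dimethyl-5-oxoheptyl 4-methylbenzenesulfonate F2. KOtBu in t-BuOH/THF would then close the same C1–C2 bond by intramolecular C-alkylation of the isopropyl-side enolate (6-enolendo-exo-tet; the other enolate could only form a cyclobutane) to racemic 2,2,6-trimethylcyclohexan-1-one F3, a compound that is also sold and could be entered directly. Tf2O with 2,6-di-tert-butyl-4-methylpyridine in CH2Cl2 would give 2,6,6-trimethylcyclohex-1-en-1-yl trifluoromethanesulfonate F4, and Stille coupling of F4 with stannane 12 under the conditions of step 12 would give 14.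

2. Step 8. Transmetalation of the tetrasubstituted, doubly flanked alkenyl boronate may be too slow, so that protodeboronation of 10 and decomposition or homocoupling of the sensitive iodide 13 compete. The fallback sets out from boronate 10 and comes back at 14, with the roles of the partners inverted. Oxidative iododeboronation (NaI, TsN(Cl)Na (chloramine-T), aqueous THF, rt) would give 2-iodo-1,3,3-trimethylcyclohex-1-ene F5. Stille coupling of F5 with stannane 12 (Pd2(dba)3, AsPh3, CuI, NMP, 50 °C) would give 14; the hindered ring partner then enters by oxidative addition, which tolerates steric load better than transmetalation.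

3. Step 15. Olefination may run on at the second formyl group of the dialdehyde to a C40 diol, and Z to E equilibration at the new double bond may stay incomplete, both lowering the supply of 25. The fallback sets out from dialdehyde 23 and comes back at 25. Mono-acetalisation of 23 with 2,2-dimethylpropane-1,3-diol (one equivalent, PPTS, CH2Cl2; recovered dialdehyde and bis-acetal are recycled) would give (2E,4E,6E)-7-(5,5-dimethyl-1,3-dioxan-2-yl)-2-methylocta-2,4,6-trienal F6. Wittig reaction of F6 with ylide 24 (from 22, NaOMe), followed by the thermal isomerisation, would give (1R)-4-[(1E,3E,5E,7E,9E,11E)-12-(5,5-dimethyl-1,3-dioxan-2-yl)-3,7-dimethyltrideca-1,3,5,7,9,11-hexaen-1-yl]-3,5,5-trimethylcyclohex-3-en-1-ol F7. Mild hydrolysis (dilute aqueous H2SO4, acetone, rt) would release 25.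

**Further compounds**

F1 | step 5 | 5-(9-borabicyclo[3.3.1]nonan-9-yl)-4,6-dimethylhept-4-en-1-yl 4-methylbenzenesulfonate | CC(C)C(B1C2CCCC1CCC2)=C(C)CCCOS(=O)(=O)c1ccc(C)cc1
F2 | step 5 | 4,6-dimethyl-5-oxoheptyl 4-methylbenzenesulfonate (racemic) | CC(C)C(=O)C(C)CCCOS(=O)(=O)c1ccc(C)cc1
F3 | step 5 | 2,2,6-trimethylcyclohexan-1-one (racemic) | CC1CCCC(C)(C)C1=O
F4 | step 5 | 2,6,6-trimethylcyclohex-1-en-1-yl trifluoromethanesulfonate | CC1=C(OS(=O)(=O)C(F)(F)F)C(C)(C)CCC1
F5 | step 8 | 2-iodo-1,3,3-trimethylcyclohex-1-ene | CC1=C(I)C(C)(C)CCC1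
F6 | step 15 | (2E,4E,6E)-7-(5,5-dimethyl-1,3-dioxan-2-yl)-2-methylocta-2,4,6-trienal | O=C/C(C)=C/C=C/C=C(C)/C1OCC(C)(C)CO1
F7 | step 15 | (1R)-4-[(1E,3E,5E,7E,9E,11E)-12-(5,5-dimethyl-1,3-dioxan-2-yl)-3,7-dimethyltrideca-1,3,5,7,9,11-hexaen-1-yl]-3,5,5-trimethylcyclohex-3-en-1-ol | O[C@@H]1CC(C)=C(/C=C/C(C)=C/C=C/C(C)=C/C=C/C=C(C)/C2OCC(C)(C)CO2)C(C)(C)C1
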